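**Retrosynthetic overview**

1. Luzonoid A is unmasked last from its tris-TBS ether; the two esters go on late (O1 on the enol-ether lactol, then O7). The C3=C4–C11H2OH unit comes from a C4 ketone (sulfonium-ylide epoxide, then epoxide-to-allylic-alcohol shift). No ring is formed after the key step.
2. Structural feature used: in the cyclopentane, C7 is a ring carbon between C6 and the oxygen-bearing C8, and C8 is bonded to the ring-fusion carbon C9. Hence C7 = carbon monoxide, C8≡C9 = an ynol ether (its oxygen becomes the tertiary 8-OH) and C5=C6 = a vinyl group, linked by the C1–O2–C3–C4 acetal chain of the oxane.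
3. One Pauson–Khand reaction of this acetal-tethered 1,7-enyne forms C5–C9, C6–C7 and C7–C8 and closes the oxane and the cyclopentenone together. Conjugate reduction/hydroxymethylation then sets C9, C8 and C10 from the convex face, and an 8-OH-directed reduction sets C7.
4. Two design points. The enyne has a single alkene: C4 is a PMB-protected carbinol from (R)-but-3-ene-1,2-diol, which steers C5 and later becomes the ketone that takes up C11 (a 2-methylene group at C4 would offer the alkyne a faster 1,6-cyclisation). The ynol ether acetal is assembled and cyclised as its Co2(CO)6 complex, because the free compound would be turned into a β-alkoxyacrylate by acid and a PMB ynol ether rearranges on heating.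
5. Building blocks: 4-methoxybenzyl alcohol, trichloroethylene and DMF (O8, C8, C9, C1); the diol (C3–C6); formaldehyde (C10); trimethylsulfonium iodide (C11); isovaleryl chloride; p-coumaric acid.

Key step: step 7

Remark: iridoid numbering is used (C1 acetal carbon, O2, C3, C4, ring fusion C5/C9, C6–C8, C10 on C8, C11 on C4; β = face of H-5 and H-9; PMB = 4-methoxybenzyl, TBS = tert-butyldimethylsilyl), and C1 is carried as an inconsequential mixture of epimers from 11 to 23, so the SMILES of those compounds leave C1 undefined.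

**Route**

Step 1
Reactants: 1 (R)-but-3-ene-1,2-diol
Product: 2 (4R)-2-(4-methoxyphenyl)-4-vinyl-1,3-dioxolane (both acetal epimers)
Conditions: 4-MeOC6H4CH(OMe)2, PPTS (cat.), CH2Cl2, rt
Reagents that add atoms: 4-methoxybenzaldehyde dimethyl acetal, COc1ccc(C(OC)OC)cc1
Why: Acid-catalysed transacetalisation closes the five-membered anisylidene acetal on the 1,2-diol without touching the stereocentre.

Step 2
Reactants: 2 (4R)-2-(4-methoxyphenyl)-4-vinyl-1,3-dioxolane
Product: 3 (R)-2-[(4-methoxybenzyl)oxy]but-3-en-1-ol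
Conditions: DIBAL-H, CH2Cl2, −78 → 0 °C; Rochelle salt
Reagents that add atoms: none
Why: Reductive acetal opening: DIBAL-H binds the less hindered primary oxygen and cleaves its bond to the acetal carbon, so the PMB group stays on the secondary allylic oxygen and the primary alcohol is freed.

Step 3
Reactants: 4 4-methoxybenzyl alcohol; 5 trichloroethylene
Product: 6 (E)-1,2-dichlorovinyl 4-methoxybenzyl ether
Conditions: KH, THF, 0 °C; then Cl2C=CHCl, −50 °C → rt
Reagents that add atoms: none
Why: Base-induced loss of HCl from trichloroethylene gives dichloroacetylene, to which the potassium alkoxide adds in an anti sense to give the (E)-1,2-dichlorovinyl ether, the standard entry to ynol ethers.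

Step 4
Reactants: 6 (E)-1,2-dichlorovinyl 4-methoxybenzyl ether
Product: 8 3-[(4-methoxybenzyl)oxy]prop-2-ynal, via lithium alkoxyacetylide 7 (not isolated)
Conditions: n-BuLi (2.2 equiv), THF, −78 → −40 °C; DMF, −78 °C; inverse quench into aq. KH2PO4, 0 °C
Reagents that add atoms: N,N-dimethylformamide, CN(C)C=O
Why: Deprotonation, loss of LiCl and Li–Cl exchange give the lithium alkoxyacetylide, which DMF formylates (acetylide formylation); the buffered inverse quench keeps dimethylamine from adding to the ynal, which is kept cold and used at once because benzyl-type ynol ethers rearrange on warming.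

Step 5
Reactants: 8 3-[(4-methoxybenzyl)oxy]prop-2-ynal
Product: 10 hexacarbonyldicobalt complex of 3,3-dimethoxy-1-[(4-methoxybenzyl)oxy]prop-1-yne, via cobalt-complexed ynal 9 (not isolated)
Conditions: Co2(CO)8, CH2Cl2, 0 °C → rt; then HC(OMe)3, MeOH, PPTS (cat.), rt
Reagents that add atoms: dicobalt octacarbonyl, O=C=[Co](=C=O)(=C=O)(=C=O)[Co](=C=O)(=C=O)(=C=O)=C=O; trimethyl orthoformate, COC(OC)OC
Why: Alkyne complexation by Co2(CO)8 masks the ynol ether, and the complexed aldehyde is then acetalised through the cobalt-stabilised (Nicholas-type) propargylic cation, which cannot be attacked at C8.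

Step 6
Reactants: 10 hexacarbonyldicobalt complex of the dimethyl acetal; 3 (R)-2-[(4-methoxybenzyl)oxy]but-3-en-1-ol
Product: 11 hexacarbonyldicobalt complex of 3-methoxy-1-[(4-methoxybenzyl)oxy]-3-{[(2R)-2-[(4-methoxybenzyl)oxy]but-3-en-1-yl]oxy}prop-1-yne (C1 epimers)
Conditions: 10 (2 equiv), CSA (10 mol %), 5 Å MS, CH2Cl2, −20 → 0 °C; Et3N
Reagents that add atoms: none
Why: Nicholas-type acetal exchange: acid ionises one methoxy group to the Co2(CO)6-stabilised α-methoxy propargyl cation, which alcohol 3 captures at C1 only, while excess 10 and sieves that take up methanol hold the exchange at the mixed acetal.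

Step 7
Reactants: 11 cobalt-complexed ynol ether acetal 1,7-enyne
Product: 12 1-methoxy-4β,8-bis[(4-methoxybenzyl)oxy]-3,4,5,6-tetrahydro-1H-cyclopenta[c]pyran-7-one (iridoid numbering; H-5β, C8=C9 enone, C1 epimers)
Conditions: NMO (8 equiv), CH2Cl2, 0 °C → rt
Reagents that add atoms: none
Why: N-Oxide removal of a CO ligand from the alkoxyalkyne–Co2(CO)6 cluster opens a site for the vinyl group, which inserts into the Co–C9 bond (C5–C9); CO then inserts and reductive elimination joins C6–C7 and C7–C8, the cluster having kept the ynol ether intact up to that point. The closest known reaction type is the amine N-oxide-promoted intramolecular Pauson–Khand reaction of cobalt-complexed alkoxyalkynes and of oxygen-tethered 1,7-enynes. The oxane closes in the alkene insertion, a 6-exo closure with respect to both π systems over the C1–O2–C3–C4 tether, and the cyclopentenone closes by carbonyl insertion into the cobaltacycle and C–C reductive elimination. C5 is the only new stereocentre and is set by the allylic C4 ether, which should sit pseudo-equatorial in the chair-like insertion transition state and so end up cis to H-5; the C5 epimer is a diastereomer and is removed by chromatography, so enantiopurity rests on the purchased diol. The step needs chemoselectivity for the vinyl group in the 1,7-mode, which is secured because 11 has only this one alkene, and the regiochemistry (oxygen on C8 next to the new carbonyl) is fixed by the tether.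

Step 8
Reactants: 12 bicyclic α-alkoxy enone
Product: 14 8β-(hydroxymethyl)-1-methoxy-4β,8α-bis[(4-methoxybenzyl)oxy]-5βH,9βH-hexahydrocyclopenta[c]pyran-7-one (C1 epimers), via silyl enol ether 13 (not isolated)
Conditions: (IPr)CuCl (5 mol %), NaOt-Bu (5 mol %), PhMe2SiH, toluene, rt; then 37% aq. HCHO, Yb(OTf)3 (20 mol %), THF, rt
Reagents that add atoms: formaldehyde, C=O
Why: Copper hydride conjugate reduction (1,4-hydrosilylation) should deliver hydride to C9 on the face of H-5 to give the cis-fused silyl enol ether, and the Lewis acid-catalysed Mukaiyama aldol with aqueous formaldehyde then attacks C8 from the same convex β-face, so that C10 is β and the PMB ether α.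

Step 9
Reactants: 14 methyl acetal ketol
Product: 15 1-hydroxy-8β-(hydroxymethyl)-4β,8α-bis[(4-methoxybenzyl)oxy]-5βH,9βH-hexahydrocyclopenta[c]pyran-7-one (lactol, C1 epimers)
Conditions: 0.5 M aq. HCl, THF, rt
Reagents that add atoms: water, O
Why: Mild aqueous acid hydrolysis of the 2-methoxyoxane acetal (glycoside-type hydrolysis) frees the lactol at a stage without silyl ethers or enol ether, the PMB ethers being stable to dilute acid.

Step 10
Reactants: 15 lactol diol
Product: 16 1,10-bis-O-TBS ether of 15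
Conditions: TBSCl, imidazole, DMF, 0 °C → rt
Reagents that add atoms: tert-butyldimethylsilyl chloride, CC(C)(C)[Si](C)(C)Cl
Why: Silylation of the primary alcohol and of the lactol hydroxyl (as for 1-O-silyl sugars) protects both for the following steps.

Step 11
Reactants: 16 bis-TBS bis-PMB ketone
Product: 17 4β,8α-dihydroxy-1-(TBS-oxy)-8β-[(TBS-oxy)methyl]-5βH,9βH-hexahydrocyclopenta[c]pyran-7-one
Conditions: DDQ, CH2Cl2/pH 7 buffer, 0 °C → rt
Reagents that add atoms: none
Why: Oxidative PMB cleavage by DDQ (benzylic hydride abstraction, then hydrolysis of the oxocarbenium ions) frees the 4β- and 8α-hydroxyls while the silyl groups stay.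

Step 12
Reactants: 17 4β,8α-diol
Product: 18 8α-hydroxy-1-(TBS-oxy)-8β-[(TBS-oxy)methyl]-5βH,9βH-hexahydrocyclopenta[c]pyran-4,7-dione
Conditions: Dess–Martin periodinane, NaHCO3, CH2Cl2, 0 °C
Reagents that add atoms: none
Why: Dess–Martin oxidation converts the only secondary alcohol into the C4 ketone, which erases the C4 stereocentre after it has done its work; the buffer is used because H-5 is now α to a carbonyl.

Step 13
Reactants: 18 4,7-dione
Product: 19 7β,8α-dihydroxy-1-(TBS-oxy)-8β-[(TBS-oxy)methyl]-5βH,9βH-hexahydrocyclopenta[c]pyran-4-one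
Conditions: Me4NBH(OAc)3, MeCN/AcOH, −30 → −20 °C
Reagents that add atoms: none
Why: Saksena–Evans hydroxyl-directed reduction: the 8α-OH binds the triacetoxyborohydride and delivers hydride to the α-face of the adjacent C7 carbonyl, giving the 7β-alcohol trans to the 8α-OH, while the C4 ketone, which has no hydroxyl in reach and is inert to this reagent, is kept.

Step 14
Reactants: 19 C4 ketone diol
Product: 20 4,11-epoxide (spiro-oxirane at C4) of the 7β,8α-diol
Conditions: Me3S+ I−, KHMDS, THF, −10 → 0 °C
Reagents that add atoms: trimethylsulfonium iodide, C[S+](C)C.[I-]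
Why: Corey–Chaykovsky epoxidation: dimethylsulfonium methylide adds to the C4 ketone faster than it enolises it and closes the spiro-epoxide, which brings in C11 (the configuration at C4 is of no consequence; excess ylide covers the two hydroxyls).

Step 15
Reactants: 20 spiro-epoxide
Product: 21 4-(hydroxymethyl)-1-(TBS-oxy)-8β-[(TBS-oxy)methyl]-1,5β,6,7,8,9β-hexahydrocyclopenta[c]pyran-7β,8α-diol (C3=C4 enol ether)
Conditions: Et2AlTMP (from TMPH, n-BuLi, Et2AlCl), toluene, 0 °C
Reagents that add atoms: none
Why: Aluminium amide-mediated isomerisation of an epoxide to an allylic alcohol: the bulky Et2AlTMP binds the epoxide oxygen and removes a syn β-hydrogen from the C3 methylene, not the hindered tertiary H-5, which gives the C3=C4 enol ether and the C11 alcohol.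

Step 16
Reactants: 21 triol
Product: 22 11-O-TBS ether of 21
Conditions: TBSCl (1.1 equiv), imidazole, CH2Cl2, −20 → 0 °C
Reagents that add atoms: tert-butyldimethylsilyl chloride, CC(C)(C)[Si](C)(C)Cl
Why: Selective silylation of the primary allylic alcohol over the hindered secondary 7-OH and the tertiary 8-OH.

Step 17
Reactants: 22 1,10,11-tris-O-TBS compound
Product: 23 10,11-bis-O-TBS lactol (1-OH, C1 epimers)
Conditions: TBAF, AcOH (1:1.5), THF, −20 °C
Reagents that add atoms: none
Why: An anomeric silyl acetal is far more labile to fluoride than alkyl silyl ethers (the lactolate is the better leaving group), so buffered TBAF at low temperature should free only the lactol, and the buffer limits ring-opening and epimerisation at C9.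

Step 18
Reactants: 23 enol-ether lactol
Product: 24 1β-O-isovaleryl-10,11-bis-O-TBS 7β,8α-diol
Conditions: isovaleryl chloride, pyridine, DMAP (cat.), CH2Cl2, −40 → 0 °C
Reagents that add atoms: isovaleryl chloride, CC(C)CC(=O)Cl
Why: O-Acylation of the equilibrating lactol should give mainly the 1β-ester, in which the acyloxy group is pseudo-axial (anomeric effect) and trans to the C9–C8 bond as in natural 1-O-acyl iridoids, and the lactol hydroxyl reacts before the hindered 7-OH and the tertiary 8-OH; any 1α-ester is removed by chromatography.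

Step 19
Reactants: 25 p-coumaric acid
Product: 27 (E)-3-[4-(TBS-oxy)phenyl]prop-2-enoic acid, via bis-silylated coumarate 26 (not isolated)
Conditions: TBSCl, imidazole, DMF, rt; then AcOH/THF/H2O, rt
Reagents that add atoms: tert-butyldimethylsilyl chloride, CC(C)(C)[Si](C)(C)Cl
Why: Exhaustive silylation followed by selective hydrolysis of the labile silyl ester leaves the phenol TBS ether and the free (E)-acid.

Step 20
Reactants: 24 1β-isovalerate diol; 27 TBS-protected p-coumaric acid
Product: 29 10,11,4'-tris-O-TBS luzonoid A, via mixed anhydride 28 (not isolated)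
Conditions: 27, 2,4,6-Cl3C6H2COCl, Et3N, toluene, rt; then 24, DMAP, rt
Reagents that add atoms: none
Why: Yamaguchi esterification: the mixed anhydride acylates the hindered secondary 7β-OH under DMAP catalysis, the tertiary 8-OH does not react and the anomeric ester is stable to these conditions.

Step 21
Reactants: 29 tris-O-TBS luzonoid A
Product: 30 luzonoid A
Conditions: HF·pyridine, pyridine, THF, 0 °C → rt
Reagents that add atoms: none
Why: Buffered fluoride desilylation cleaves the two primary silyl ethers and the aryl silyl ether without base, so the anomeric ester, the coumarate and the enol ether acetal should survive and no acyl migration to O10 is promoted.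

**Compound list**

1 | (R)-but-3-ene-1,2-diol | OC[C@H](O)C=C | starting material
2 | (4R)-2-(4-methoxyphenyl)-4-vinyl-1,3-dioxolane | C=C[C@@H]1COC(c2ccc(OC)cc2)O1 | intermediate
3 | (R)-2-[(4-methoxybenzyl)oxy]but-3-en-1-ol | OC[C@H](OCc1ccc(OC)cc1)C=C | intermediate
4 | 4-methoxybenzyl alcohol | COc1ccc(CO)cc1 | starting material
5 | trichloroethylene | ClC=C(Cl)Cl | starting material
6 | (E)-1,2-dichlorovinyl 4-methoxybenzyl ether | COc1ccc(CO/C(Cl)=C\Cl)cc1 | intermediate
7 | lithium [(4-methoxybenzyl)oxy]acetylide | [Li]C#COCc1ccc(OC)cc1 | intermediate (not isolated)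
8 | 3-[(4-methoxybenzyl)oxy]prop-2-ynal | O=CC#COCc1ccc(OC)cc1 | intermediate
9 | hexacarbonyldicobalt complex of 8 | COc1ccc(COC23C4(C=O)[Co]2(=C=O)(=C=O)(=C=O)[Co]34(=C=O)(=C=O)=C=O)cc1 | intermediate (not isolated)
10 | hexacarbonyldicobalt complex of 3,3-dimethoxy-1-[(4-methoxybenzyl)oxy]prop-1-yne | COc1ccc(COC23C4(C(OC)OC)[Co]2(=C=O)(=C=O)(=C=O)[Co]34(=C=O)(=C=O)=C=O)cc1 | intermediate
11 | hexacarbonyldicobalt complex of the PMB ynol ether (2R)-2-(PMB-oxy)but-3-enyl methyl acetal (key-step precursor) | COc1ccc(COC23C4(C(OC)OC[C@H](OCc5ccc(OC)cc5)C=C)[Co]2(=C=O)(=C=O)(=C=O)[Co]34(=C=O)(=C=O)=C=O)cc1 | intermediate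
12 | 1-methoxy-4β,8-bis(PMB-oxy)-3,4,5,6-tetrahydro-1H-cyclopenta[c]pyran-7-one, H-5β (key-step product) | COC1OC[C@H](OCc2ccc(OC)cc2)[C@H]3CC(=O)C(OCc2ccc(OC)cc2)=C13 | intermediate
13 | 7-O-dimethylphenylsilyl enol ether (C7=C8), H-5β, H-9β | COC1OC[C@H](OCc2ccc(OC)cc2)[C@H]3CC(O[Si](C)(C)c2ccccc2)=C(OCc2ccc(OC)cc2)[C@@H]13 | intermediate (not isolated)
14 | 8β-(hydroxymethyl)-1-methoxy-4β,8α-bis(PMB-oxy)-5βH,9βH-hexahydrocyclopenta[c]pyran-7-one | COC1OC[C@H](OCc2ccc(OC)cc2)[C@H]3CC(=O)[C@](OCc2ccc(OC)cc2)(CO)[C@@H]13 | intermediate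
15 | 1-hydroxy analogue of 14 (lactol) | OC1OC[C@H](OCc2ccc(OC)cc2)[C@H]3CC(=O)[C@](OCc2ccc(OC)cc2)(CO)[C@@H]13 | intermediate
16 | 1,10-bis-O-TBS ether of 15 | CC(C)(C)[Si](C)(C)OC1OC[C@H](OCc2ccc(OC)cc2)[C@H]3CC(=O)[C@](OCc2ccc(OC)cc2)(CO[Si](C)(C)C(C)(C)C)[C@@H]13 | intermediate
17 | 4β,8α-dihydroxy-1-(TBS-oxy)-8β-[(TBS-oxy)methyl]-5βH,9βH-hexahydrocyclopenta[c]pyran-7-one | CC(C)(C)[Si](C)(C)OC1OC[C@H](O)[C@H]3CC(=O)[C@](O)(CO[Si](C)(C)C(C)(C)C)[C@@H]13 | intermediate
18 | 8α-hydroxy-1-(TBS-oxy)-8β-[(TBS-oxy)methyl]-5βH,9βH-hexahydrocyclopenta[c]pyran-4,7-dione | CC(C)(C)[Si](C)(C)OC1OCC(=O)[C@H]3CC(=O)[C@](O)(CO[Si](C)(C)C(C)(C)C)[C@@H]13 | intermediate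
19 | 7β,8α-dihydroxy-1-(TBS-oxy)-8β-[(TBS-oxy)methyl]-5βH,9βH-hexahydrocyclopenta[c]pyran-4-one | CC(C)(C)[Si](C)(C)OC1OCC(=O)[C@H]3C[C@H](O)[C@](O)(CO[Si](C)(C)C(C)(C)C)[C@@H]13 | intermediate
20 | 4,11-epoxide (spiro-oxirane at C4) of the 1,10-bis-O-TBS 7β,8α-diol | CC(C)(C)[Si](C)(C)OC1OCC2(CO2)[C@H]3C[C@H](O)[C@](O)(CO[Si](C)(C)C(C)(C)C)[C@@H]13 | intermediate
21 | 4-(hydroxymethyl)-1-(TBS-oxy)-8β-[(TBS-oxy)methyl]-1,5β,6,7,8,9β-hexahydrocyclopenta[c]pyran-7β,8α-diol | CC(C)(C)[Si](C)(C)OC1OC=C(CO)[C@H]3C[C@H](O)[C@](O)(CO[Si](C)(C)C(C)(C)C)[C@@H]13 | intermediate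
22 | 11-O-TBS ether of 21 | CC(C)(C)[Si](C)(C)OC1OC=C(CO[Si](C)(C)C(C)(C)C)[C@H]3C[C@H](O)[C@](O)(CO[Si](C)(C)C(C)(C)C)[C@@H]13 | intermediate
23 | 10,11-bis-O-TBS enol-ether lactol (1,7β,8α-triol) | OC1OC=C(CO[Si](C)(C)C(C)(C)C)[C@H]3C[C@H](O)[C@](O)(CO[Si](C)(C)C(C)(C)C)[C@@H]13 | intermediate
24 | 1β-O-isovaleryl-10,11-bis-O-TBS 7β,8α-diol | CC(C)CC(=O)O[C@@H]1OC=C(CO[Si](C)(C)C(C)(C)C)[C@H]3C[C@H](O)[C@](O)(CO[Si](C)(C)C(C)(C)C)[C@@H]13 | intermediate
25 | p-coumaric acid | OC(=O)/C=C/c1ccc(O)cc1 | starting material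
26 | TBS (E)-3-[4-(TBS-oxy)phenyl]prop-2-enoate | CC(C)(C)[Si](C)(C)OC(=O)/C=C/c1ccc(O[Si](C)(C)C(C)(C)C)cc1 | intermediate (not isolated)
27 | (E)-3-[4-(TBS-oxy)phenyl]prop-2-enoic acid | OC(=O)/C=C/c1ccc(O[Si](C)(C)C(C)(C)C)cc1 | intermediate
28 | mixed anhydride of 27 with 2,4,6-trichlorobenzoic acid | O=C(OC(=O)/C=C/c1ccc(O[Si](C)(C)C(C)(C)C)cc1)c1c(Cl)cc(Cl)cc1Cl | intermediate (not isolated)
29 | 10,11,4'-tris-O-TBS luzonoid A | CC(C)CC(=O)O[C@@H]1OC=C(CO[Si](C)(C)C(C)(C)C)[C@H]3C[C@H](OC(=O)/C=C/c2ccc(O[Si](C)(C)C(C)(C)C)cc2)[C@](O)(CO[Si](C)(C)C(C)(C)C)[C@@H]13 | intermediate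
30 | luzonoid A | CC(C)CC(=O)O[C@@H]1OC=C(CO)[C@H]2C[C@H](OC(=O)/C=C/c3ccc(O)cc3)[C@](O)(CO)[C@@H]12 | target

**Step count and risks**

Total steps: 21. Longest linear sequence: 18 steps (from 4 through steps 3–18, 20 and 21).

The three steps most likely to fail:

Step 7. The alkene may insert with a poor or reversed facial sense at C5, since the allylic ether is the only controller, and insertion in the 1,7-mode may be slow. A poor ratio costs material only, because the C5 epimer is a diastereomer. If the sense is reversed, the controller is changed to the enantiomeric diol so that the major isomer has the natural C5. (S)-But-3-ene-1,2-diol F1 is converted under the conditions of steps 1 and 2 into the anisylidene acetal F2 and the (S)-alcohol F3. F3 is exchanged into 10 to give the cobalt complex F4, and the Pauson–Khand reaction gives the 4α-PMB-oxy enone F5 with H-5β. The conditions of steps 8–11 then give the silyl enol ether F6, the ketol F7, the lactol F8, the bis-silyl ether F9 and the 4α,8α-diol F10. Dess–Martin oxidation of F10 removes the C4 stereocentre. This fallback sets out from 10 and comes back at 18.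

Step 8. Hydride may be delivered to the wrong face of C9 (trans ring fusion), 1,2-reduction may compete, or the silyl enol ether may be protonated before the aldol. The fallback sets out from 12. Heterogeneous hydrogenation (H2, Pd/C, pyridine as poison to spare the PMB ethers, EtOAc) adds both hydrogens to the convex face of C8=C9 and gives the cis-fused α-alkoxy ketone F11. Soft enolisation (TMSOTf, Et3N, CH2Cl2) toward the oxygen-bearing C8 gives the trimethylsilyl enol ether F12. The same Yb(OTf)3/aqueous formaldehyde aldol then comes back at 14.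

Step 15. The base may remove H-5 instead of a C3 hydrogen (C4=C5 isomer), or the aluminium-activated epoxide may be opened by the nearby 8α-oxygen. The fallback sets out from 20. Titanocene(III) chloride (Cp2TiCl2, Mn, THF, rt) opens the epoxide homolytically to the tertiary C4 radical with titanium on O11. The titanium(III)-mediated loss of a β-hydrogen is expected to take the weaker C–H bonds next to O2, without a Lewis-acidic aluminium centre. It comes back at 21 and makes no new compound.

**Further compounds**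

F1 | step 7 | (S)-but-3-ene-1,2-diol | OC[C@@H](O)C=C
F2 | step 7 | (4S)-2-(4-methoxyphenyl)-4-vinyl-1,3-dioxolane | C=C[C@H]1COC(c2ccc(OC)cc2)O1
F3 | step 7 | (S)-2-[(4-methoxybenzyl)oxy]but-3-en-1-ol | OC[C@@H](OCc1ccc(OC)cc1)C=C
F4 | step 7 | hexacarbonyldicobalt complex of the (2S)-enyne mixed acetal | COc1ccc(COC23C4(C(OC)OC[C@@H](OCc5ccc(OC)cc5)C=C)[Co]2(=C=O)(=C=O)(=C=O)[Co]34(=C=O)(=C=O)=C=O)cc1
F5 | step 7 | 4α-PMB-oxy epimer of enone 12 | COC1OC[C@@H](OCc2ccc(OC)cc2)[C@H]3CC(=O)C(OCc2ccc(OC)cc2)=C13
F6 | step 7 | 4α-PMB-oxy epimer of silyl enol ether 13 | COC1OC[C@@H](OCc2ccc(OC)cc2)[C@H]3CC(O[Si](C)(C)c2ccccc2)=C(OCc2ccc(OC)cc2)[C@@H]13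
F7 | step 7 | 4α-PMB-oxy epimer of ketol 14 | COC1OC[C@@H](OCc2ccc(OC)cc2)[C@H]3CC(=O)[C@](OCc2ccc(OC)cc2)(CO)[C@@H]13
F8 | step 7 | 4α-PMB-oxy epimer of lactol 15 | OC1OC[C@@H](OCc2ccc(OC)cc2)[C@H]3CC(=O)[C@](OCc2ccc(OC)cc2)(CO)[C@@H]13
F9 | step 7 | 4α-PMB-oxy epimer of bis-silyl ether 16 | CC(C)(C)[Si](C)(C)OC1OC[C@@H](OCc2ccc(OC)cc2)[C@H]3CC(=O)[C@](OCc2ccc(OC)cc2)(CO[Si](C)(C)C(C)(C)C)[C@@H]13
F10 | step 7 | 4α-hydroxy epimer of diol 17 | CC(C)(C)[Si](C)(C)OC1OC[C@@H](O)[C@H]3CC(=O)[C@](O)(CO[Si](C)(C)C(C)(C)C)[C@@H]13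
F11 | step 8 | 1-methoxy-4β,8α-bis(PMB-oxy)-5βH,8βH,9βH-hexahydrocyclopenta[c]pyran-7-one | COC1OC[C@H](OCc2ccc(OC)cc2)[C@H]3CC(=O)[C@@H](OCc2ccc(OC)cc2)[C@@H]13
F12 | step 8 | 7-O-trimethylsilyl enol ether (C7=C8) of F11 | COC1OC[C@H](OCc2ccc(OC)cc2)[C@H]3CC(O[Si](C)(C)C)=C(OCc2ccc(OC)cc2)[C@@H]13
F0 | step 15 | none | none
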